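## Analysis of the target

The target is a daucane diester, (3R,3aS,4S,8S,8aS)-3-hydroxy-6,8a-dimethyl-8-{[(2Z)-2-methylbut-2-enoyl]oxy}-3-(propan-2-yl)-1,2,3,3a,4,5,8,8a-octahydroazulen-4-yl 4-hydroxybenzoate. In the daucane numbering used throughout, the five-membered ring is C1(Me)–C2–C3–C4(OH)(iPr)–C5(H) and the seven-membered ring is C1–C5–C6(OAr)–C7–C8(Me)=C9–C10(OAng); the configuration is 1S,4R,5S,6S,10S. The rings are trans-fused: the C1 methyl, the C4 hydroxyl and the C10 oxygen lie on the β face, while H5, the C6 oxygen and the isopropyl group lie on the α face, so five contiguous stereocentres run from C4 over C5 and C1 to C6 and C10. The sensitive groups are the angelate (a Z-enoate that isomerises to the tiglate under basic or nucleophilic acylation), the allylic ester at C10, the tertiary C4 alcohol (β to C6, so prone to dehydration or retro-aldol cleavage once C6 is a carbonyl) and the free phenol. The synthesis is hard for three reasons: C1 is quaternary and sits beside the fully substituted C4–C5 region, the two secondary alcohols at C6 and C10 must carry two different acyl groups, and the alkene must lie at C8=C9 and nowhere else. The strategy rests on one feature: the quaternary C1 is bonded to C5, and C5 lies between the oxygenated C4 and C6. Read backwards, C5 is a carbenoid carbon between a C4 ketone and a C6 ester, and C1 is a tertiary C–H carbon of an open chain whose configuration comes from a cheap chiral hydroxy ester, with C10 as its CH2O arm. All other stereocentres are then set relative to C1.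

## Retrosynthetic reasoning

**Acyl groups last.** The C10–O angeloyl bond, the C6–O aroyl bond and the phenol O–Si bond are cut first: 36 comes from 35, 35 from 32 and 33, 32 from 31, and 31 from 27 and 30 (30 from 28). Esters cannot survive the organometallic steps and the angelate isomerises easily, so both are attached at the end. The gain is 27, in which C10 is a ketone and C6 an alcohol, so each acid meets only one free secondary hydroxyl. Forward, C6 must be acylated beside an unreactive tertiary alcohol, the C10 ketone reduced from the α face, and the angelate introduced without Z/E isomerisation.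

**C8=C9 and the C10 oxidation level.** 27 comes from 26 by oxidation of the allylic alcohol only, and 26 from 25 by cutting C8=C9 (ring-closing metathesis in the forward sense). Cutting here places the trisubstituted alkene exactly where the target has it, with no later isomerisation, and it makes the C10 hydroxyl allylic while the C6 hydroxyl is not. That difference is what separates the two carbinols.

**C9–C10 and C6–C7.** 25 is cut at C10–C9 to 23 and 24, and 23 at C6–C7 to 20 and 21. Both carbinol carbons become aldehydes on the cyclopentane, which reduces the problem to the monocyclic dialdehyde 20. Forward, the first addition must choose the C6 aldehyde over the C10 aldehyde and the correct face of C6; the free C4 hydroxyl is kept for this, as a chelating group.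

**C4–isopropyl.** 20 comes from 19 and 18, and 18 from ketone 15 and 16 by cutting the C4–isopropyl bond. The addition must occur anti to the C5 substituent so that the hydroxyl ends up cis to the C1 methyl.

**Oxidation levels and C5.** 15 comes from 14, 13 and 12, and 12 from 11. No skeletal bond is cut; the ester carbon becomes the C6 carbinol and the pivalate is removed. The hydrogenation of 11 to 12 is placed here because C5 of 11 is epimerisable, and this is the point at which it can be fixed under catalyst control.

**C1–C5 (key disconnection).** 11 is cut between C1 and C5 to give the acyclic diazo keto ester 10. The cut removes the ring and the quaternary centre together, and leaves a chain with a single tertiary stereocentre. Forward, the insertion must occur at C1–H with retention and not at C10–H.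

**The chain.** 10 comes from 9 and 8 by protecting-group exchange, 8 from 7 by diazo transfer, and 7 by cutting C2–C3 into iodide 4 and the acetoacetate unit 5. 4 comes from 3, 2 and 1. The stereocentre of 1 becomes C1 of the target unchanged.

## Alternatives that were turned down

**Alternative 1:** C6–C7 and C9–C10 are cut together. The seven-membered ring is closed last from a cyclopentane 1,4-dialdehyde, (1S,2R,3R)-1-methyl-3-(propan-2-yl)-3-(triethylsilyloxy)cyclopentane-1,2-dicarbaldehyde A2, and a three-carbon bis-allyl donor, 3-iodo-2-(iodomethyl)prop-1-ene A3.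
- Forward key step: a zerovalent metal turns A3 into an allylmetal that adds to one aldehyde of A2; the second allyl terminus then adds to the other aldehyde within the molecule and gives (1S,4R,5S,6S,10S)-8-methylidene-4-(triethylsilyloxy)daucane-6,10-diol A1.
- For it: ring and both carbinols arise in one operation, and no choice between the two aldehydes is needed because both react. On ring-closure step economy it is stronger than the chosen route, which needs three steps (23, 25, 26) for the same bonds.
- Against it: it does not make the cyclopentane with the quaternary C1, so it is an end-game rather than a solution to the main problem. The two new hydroxyls of A1 are both homoallylic and chemically alike although they must carry different acyl groups. The configuration at C10 has no clear control element. The exocyclic alkene must still be moved to C8=C9 and not to C7=C8.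
- Comparison: the chosen route forms the alkene in place and obtains an allylic/non-allylic pair of alcohols (26) that can be told apart by oxidation. Dialdehyde 20 is the free-hydroxyl analogue of A2, so this closure stays available.

**Alternative 2:** C1–C10 and C5–C6 are cut on a cyclopentanone.
- Forward key step: 3-methylcyclopent-2-en-1-one A5 takes up a vinyl group at C1 by copper-catalysed asymmetric conjugate addition of a vinylaluminium nucleophile, and the aluminium enolate is trapped at C5 with formaldehyde A6, giving (2S,3R)-2-(hydroxymethyl)-3-methyl-3-vinylcyclopentan-1-one A4.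
- For it: one flask delivers the quaternary C1, C10 (as vinyl), C6 and the C4 ketone, and both A5 and A6 are bulk chemicals. A4 corresponds to the stage of 15, which the chosen route reaches only after a dozen steps, so on step economy this alternative is clearly stronger.
- Against it: building a quaternary centre by enantioselective conjugate addition to a β-substituted five-membered enone such as A5 with a vinyl donor is a demanding case, and the enantiomeric purity of the whole synthesis would depend on catalyst tuning. The aldol trapping with A6 occurs next to the new quaternary carbon. A4 is a β-hydroxy ketone that loses water or formaldehyde easily. The trans relation at C5 rests on the same small methyl/vinyl size difference.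
- Comparison: the chosen strategy takes the absolute configuration from the chiral pool and passes it to C1 by a stereospecific, retentive step, so enantiopurity does not depend on a catalyst.

**Alternative 3:** C1–C5 and C6–C7 are cut together.
- Forward key step: (S)-terpinen-4-ol A9, which already holds the C4 carbinol with its isopropyl group, is cleaved and elaborated to (3R,6E)-6-methyl-7-(2-methylcyclopropyl)-3-(propan-2-yl)-3-(triethylsilyloxy)hept-6-en-1-yne A8. A (5+2) cycloaddition catalysed by [Rh(CO)2Cl]2 between the alkyne and the vinylcyclopropane of A8 closes both rings to (1R,4R,8S)-dauca-5,9-dien-4-ol triethylsilyl ether A7.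
- For it: both rings in one step, and C4 from the chiral pool with the correct substituents. On ring-forming economy it is the strongest of all the routes.
- Against it: the quaternary C1 would arise from the trisubstituted alkene terminus of A8, with its configuration controlled only by the remote, fully substituted C4. A7 has the wrong oxidation pattern, so C6–O, H5, C10–O and the C8=C9 alkene would have to be installed by late hydration and allylic transposition steps, each needing face and site control. Commercial A9 is of limited enantiomeric purity.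
- Comparison: the chosen strategy fixes C1 first and with certainty and then adds each oxygen at the correct oxidation level by standard carbonyl chemistry.

Key step: step 8

## Route

Remark on the chemistry: bicyclic compounds are named on the daucane skeleton with the numbering above. C5 of 11 lies between two carbonyl groups and equilibrates; 11 is drawn with the C5 configuration that step 9 selects.

Step 1
Reactants: 1 methyl (R)-3-hydroxy-2-methylpropanoate
Product: 2 methyl (R)-3-(tert-butyldimethylsilyloxy)-2-methylpropanoate
Conditions: TBSCl, imidazole, DMF, 0 °C to rt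
Reagents that add atoms: tert-butyldimethylsilyl chloride, CC(C)(C)[Si](C)(C)Cl
Why: Imidazole-mediated silylation of a primary alcohol; the stereocentre is not touched.

Step 2
Reactants: 2 methyl (R)-3-(tert-butyldimethylsilyloxy)-2-methylpropanoate
Product: 3 (S)-3-(tert-butyldimethylsilyloxy)-2-methylpropan-1-ol
Conditions: iBu2AlH, CH2Cl2, −78 to 0 °C
Reagents that add atoms: none
Why: Hydride reduction of the ester to the primary alcohol at low temperature, where the α-stereocentre is not enolised; the descriptor changes only because the priorities change.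

Step 3
Reactants: 3 (S)-3-(tert-butyldimethylsilyloxy)-2-methylpropan-1-ol
Product: 4 (R)-tert-butyl(3-iodo-2-methylpropoxy)dimethylsilane
Conditions: PPh3, I2, imidazole, CH2Cl2, 0 °C to rt
Reagents that add atoms: iodine, II
Why: Appel-type iodination of the primary alcohol; substitution occurs at the CH2 group, not at the stereocentre.

Step 4
Reactants: 5 methyl acetoacetate; 4 (R)-tert-butyl(3-iodo-2-methylpropoxy)dimethylsilane
Product: 7 methyl (S)-7-(tert-butyldimethylsilyloxy)-6-methyl-3-oxoheptanoate, via lithium sodium dianion of methyl acetoacetate 6 (not isolated)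
Conditions: NaH, THF, 0 °C; n-BuLi, 0 °C; then 4, 0 °C to rt; aq. NH4Cl
Reagents that add atoms: none
Why: γ-Alkylation of the acetoacetate dianion: the more basic terminal carbanion reacts with the primary iodide; the β-branch slows the SN2 step but does not divert it, and excess dianion is used.

Step 5
Reactants: 7 methyl (S)-7-(tert-butyldimethylsilyloxy)-6-methyl-3-oxoheptanoate
Product: 8 methyl (S)-7-(tert-butyldimethylsilyloxy)-2-diazo-6-methyl-3-oxoheptanoate
Conditions: 4-acetamidobenzenesulfonyl azide, Et3N, MeCN, 0 °C to rt
Reagents that add atoms: 4-acetamidobenzenesulfonyl azide, CC(=O)Nc1ccc(cc1)S(=O)(=O)N=[N+]=[N-]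
Why: Regitz diazo transfer to the active methylene between ketone and ester.

Step 6
Reactants: 8 methyl (S)-7-(tert-butyldimethylsilyloxy)-2-diazo-6-methyl-3-oxoheptanoate
Product: 9 methyl (S)-2-diazo-7-hydroxy-6-methyl-3-oxoheptanoate
Conditions: HF·pyridine, pyridine, THF, 0 °C to rt
Reagents that add atoms: none
Why: Fluoride desilylation; the doubly acceptor-substituted diazo group tolerates buffered HF. The exchange is done after diazo transfer because the free δ-hydroxy β-keto ester would close to a lactol and dehydrate to a cyclic enol ether, which the diazo-conjugated ketone does not do.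

Step 7
Reactants: 9 methyl (S)-2-diazo-7-hydroxy-6-methyl-3-oxoheptanoate
Product: 10 methyl (6S)-2-diazo-6-methyl-3-oxo-7-(pivaloyloxy)heptanoate
Conditions: pivaloyl chloride, pyridine, DMAP (cat.), CH2Cl2, 0 °C to rt
Reagents that add atoms: pivaloyl chloride, CC(C)(C)C(Cl)=O
Why: DMAP-catalysed acylation of the primary alcohol; the pivalate removes the O–H insertion pathway and makes the C10–H bonds electron-poor for the next step.

Step 8
Reactants: 10 methyl (6S)-2-diazo-6-methyl-3-oxo-7-(pivaloyloxy)heptanoate
Product: 11 methyl (1R,5S)-5-methyl-2-oxo-5-(pivaloyloxymethyl)cyclopentane-1-carboxylate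
Conditions: Rh2(OAc)4 (1 mol %), CH2Cl2, 25–40 °C, slow addition of 10
Reagents that add atoms: none
Why: Rh2(OAc)4 takes up the diazo carbon of 10 and loses N2 to give an electrophilic rhodium carbenoid at C5, flanked by the C4 ketone and the C6 ester. The carbenoid inserts into the C1–H bond through a concerted three-centre transition state in which the new C–C bond forms on the face from which hydrogen leaves, so the 6S methine of 10 becomes the quaternary C1 with retention. The closest known reaction type is the dirhodium-catalysed 1,5 C–H insertion of α-diazo β-keto esters into tertiary C–H bonds. The cyclopentane closes in the 1,5 mode: the carbenoid carbon and the C–H carbon are separated by C4, C3 and C2, and a chair-like six-centre array that includes the migrating hydrogen gives the five-membered ring. C1 is controlled by the stereocentre of 1 through the retentive mechanism; C5 forms as an equilibrating mixture with its epimer and the enol and is fixed only in step 9. The step needs site selectivity against the two C10–H bonds (six-membered mode, next to oxygen) and the methyl C–H bonds: C1–H is the only 1,5 C–H bond and is a methine, the most reactive class, and the pivalate lowers the hydride character of C10–H and excludes the ylide and O–H pathways of an ether or free oxygen. A 1,2-hydride shift cannot compete because both neighbours of the carbenoid carbon are carbonyl carbons.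

Step 9
Reactants: 11 methyl (1R,5S)-5-methyl-2-oxo-5-(pivaloyloxymethyl)cyclopentane-1-carboxylate
Product: 12 methyl (1R,2R,5S)-2-hydroxy-5-methyl-5-(pivaloyloxymethyl)cyclopentane-1-carboxylate
Conditions: RuCl2[(R)-BINAP] (1 mol %), H2 (100 atm), CH2Cl2, 50 °C
Reagents that add atoms: none
Why: Noyori asymmetric hydrogenation of a cyclic α-substituted β-keto ester with dynamic kinetic resolution: the C5 epimers of 11 interconvert through the enol faster than they are reduced, and the (R)-BINAP ruthenium hydride reduces the epimer with R configuration at the ester-bearing carbon through the ester-chelated transition state, giving the trans hydroxy ester as it gives the (1R,2R) product from methyl 2-oxocyclopentanecarboxylate. Because methyl and pivaloyloxymethyl on C1 differ little in size, the substrate bias is small and the catalyst should decide C5. The C4 carbinol configuration does not matter, since C4 is reoxidised in step 12.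

Step 10
Reactants: 12 methyl (1R,2R,5S)-2-hydroxy-5-methyl-5-(pivaloyloxymethyl)cyclopentane-1-carboxylate
Product: 13 (1R,2S,3S)-2,3-bis(hydroxymethyl)-3-methylcyclopentan-1-ol
Conditions: LiAlH4, THF, 0 °C to rt; Fieser work-up
Reagents that add atoms: none
Why: Hydride reduction of the methyl ester to the C6 carbinol and reductive cleavage of the pivalate in one operation; C5 is no longer α to a carbonyl group once the ester is reduced.

Step 11
Reactants: 13 (1R,2S,3S)-2,3-bis(hydroxymethyl)-3-methylcyclopentan-1-ol
Product: 14 (1R,2S,3S)-2,3-bis[(tert-butyldimethylsilyloxy)methyl]-3-methylcyclopentan-1-ol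
Conditions: TBSCl (2.2 equiv), Et3N, DMAP (cat.), CH2Cl2, 0 °C to rt
Reagents that add atoms: tert-butyldimethylsilyl chloride, CC(C)(C)[Si](C)(C)Cl
Why: Selective silylation of the two primary alcohols; the secondary ring alcohol beside the substituted C5 reacts much more slowly with the bulky silyl chloride under amine/DMAP conditions.

Step 12
Reactants: 14 (1R,2S,3S)-2,3-bis[(tert-butyldimethylsilyloxy)methyl]-3-methylcyclopentan-1-ol
Product: 15 (2S,3S)-2,3-bis[(tert-butyldimethylsilyloxy)methyl]-3-methylcyclopentan-1-one
Conditions: Pr4N[RuO4] (5 mol %), N-methylmorpholine N-oxide, 4 Å MS, CH2Cl2, rt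
Reagents that add atoms: none
Why: Ley–Griffith oxidation of the secondary alcohol under neutral conditions, which spare the α-stereocentre C5 and the β-silyloxy group.

Step 13
Reactants: 15 (2S,3S)-2,3-bis[(tert-butyldimethylsilyloxy)methyl]-3-methylcyclopentan-1-one; 16 isopropylmagnesium chloride
Product: 18 (1R,2S,3S)-2,3-bis[(tert-butyldimethylsilyloxy)methyl]-3-methyl-1-(propan-2-yl)cyclopentan-1-ol, via isopropylcerium dichloride 17 (not isolated)
Conditions: CeCl3 (anhydrous), THF, −78 °C; 16, −78 °C; then 15, −78 to 0 °C
Reagents that add atoms: none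
Why: Organocerium 1,2-addition: the weakly basic cerium reagent adds to the hindered, enolisable ketone without enolisation or β-hydride reduction. It approaches C4 from the α face, anti to the adjacent C5 silyloxymethyl group, so the hydroxyl ends on the β face (4R), cis to the C1 methyl.

Step 14
Reactants: 18 (1R,2S,3S)-2,3-bis[(tert-butyldimethylsilyloxy)methyl]-3-methyl-1-(propan-2-yl)cyclopentan-1-ol
Product: 19 (1R,2S,3S)-2,3-bis(hydroxymethyl)-3-methyl-1-(propan-2-yl)cyclopentan-1-ol
Conditions: Bu4NF, THF, 0 °C to rt
Reagents that add atoms: none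
Why: Fluoride cleavage of both primary silyl ethers; no other group in 18 responds to fluoride.

Step 15
Reactants: 19 (1R,2S,3S)-2,3-bis(hydroxymethyl)-3-methyl-1-(propan-2-yl)cyclopentan-1-ol
Product: 20 (1S,2R,3R)-3-hydroxy-1-methyl-3-(propan-2-yl)cyclopentane-1,2-dicarbaldehyde
Conditions: (COCl)2, DMSO, CH2Cl2, −78 °C; Et3N, −78 to −20 °C
Reagents that add atoms: none
Why: Double Swern oxidation: both primary alcohols are activated before base is added, so no hydroxy aldehyde is present to form a lactol, and the tertiary alcohol cannot be oxidised. C5 is now epimerisable, but the configuration with C6 trans to the isopropyl group is the stable one.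

Step 16
Reactants: 20 (1S,2R,3R)-3-hydroxy-1-methyl-3-(propan-2-yl)cyclopentane-1,2-dicarbaldehyde; 21 3-bromo-2-methylprop-1-ene
Product: 23 (1S,2S,3R)-3-hydroxy-2-[(1S)-1-hydroxy-3-methylbut-3-en-1-yl]-1-methyl-3-(propan-2-yl)cyclopentane-1-carbaldehyde, via 2-methylallylindium sesquibromide 22 (not isolated)
Conditions: In powder (1.2 equiv), 21 (1.2 equiv), THF/H2O 1:1, rt
Reagents that add atoms: none
Why: Indium-mediated Barbier allylation in aqueous THF: the allylindium reagent adds to the C6 aldehyde, which is activated by chelation to the free C4 hydroxyl, in preference to the C10 aldehyde on the quaternary carbon. In the six-membered chelate on the β face the reagent attacks the carbonyl face next to H5 and away from C1 and its methyl group (Cram-chelate model), which gives the 6S carbinol. A lactol between the new hydroxyl and C10 is disfavoured because C6 and C10 are trans on the cyclopentane.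

Step 17
Reactants: 23 (1S,2S,3R)-3-hydroxy-2-[(1S)-1-hydroxy-3-methylbut-3-en-1-yl]-1-methyl-3-(propan-2-yl)cyclopentane-1-carbaldehyde; 24 vinylmagnesium bromide
Product: 25 (1R,2S,3S)-2-[(1S)-1-hydroxy-3-methylbut-3-en-1-yl]-3-[(1RS)-1-hydroxyprop-2-en-1-yl]-3-methyl-1-(propan-2-yl)cyclopentan-1-ol
Conditions: 24 (4 equiv), THF, −78 to −20 °C
Reagents that add atoms: none
Why: Grignard addition to the remaining aldehyde after deprotonation of the two hydroxyl groups. Both C10 epimers are carried on, because C10 is oxidised in step 19 and set in step 22.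

Step 18
Reactants: 25 (1R,2S,3S)-2-[(1S)-1-hydroxy-3-methylbut-3-en-1-yl]-3-[(1RS)-1-hydroxyprop-2-en-1-yl]-3-methyl-1-(propan-2-yl)cyclopentan-1-ol
Product: 26 (1S,4R,5S,6S,10RS)-dauc-8-ene-4,6,10-triol
Conditions: second-generation Hoveyda–Grubbs catalyst (10 mol %), 1,4-benzoquinone (20 mol %), toluene (0.005 M), 80 °C
Reagents that add atoms: none
Why: Ring-closing metathesis between the vinyl carbinol and the 1,1-disubstituted alkene closes the seven-membered ring and places the trisubstituted alkene at C8=C9. Free hydroxyl groups are tolerated, and the quinone suppresses ruthenium hydride isomerisation of the allylic alcohol.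

Step 19
Reactants: 26 (1S,4R,5S,6S,10RS)-dauc-8-ene-4,6,10-triol
Product: 27 (1S,4R,5S,6S)-4,6-dihydroxydauc-8-en-10-one
Conditions: MnO2 (activated, excess), CH2Cl2, rt
Reagents that add atoms: none
Why: MnO2 oxidises only the allylic C10 alcohol and leaves the homoallylic C6 and tertiary C4 alcohols, so both C10 epimers converge on one enone and the two secondary oxygens are now differentiated.

Step 20
Reactants: 28 4-hydroxybenzoic acid
Product: 30 4-(triisopropylsilyloxy)benzoic acid, via triisopropylsilyl 4-(triisopropylsilyloxy)benzoate 29 (not isolated)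
Conditions: triisopropylsilyl chloride (2.2 equiv), imidazole, DMF, rt; then AcOH/THF/H2O, rt
Reagents that add atoms: triisopropylsilyl chloride, CC(C)[Si](Cl)(C(C)C)C(C)C
Why: Silylation of both acidic hydroxyls, then selective hydrolysis of the much more labile silyl ester; the aryl silyl ether stays.

Step 21
Reactants: 27 (1S,4R,5S,6S)-4,6-dihydroxydauc-8-en-10-one; 30 4-(triisopropylsilyloxy)benzoic acid
Product: 31 (1S,4R,5S,6S)-4-hydroxy-10-oxodauc-8-en-6-yl 4-(triisopropylsilyloxy)benzoate
Conditions: N,N'-dicyclohexylcarbodiimide, DMAP, CH2Cl2, 0 °C to rt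
Reagents that add atoms: none
Why: Steglich esterification of the only secondary hydroxyl; the tertiary C4 alcohol beside the isopropyl group is not acylated under these conditions. Mild base and low temperature are chosen to avoid vinylogous elimination of the new ester across the enone.

Step 22
Reactants: 31 (1S,4R,5S,6S)-4-hydroxy-10-oxodauc-8-en-6-yl 4-(triisopropylsilyloxy)benzoate
Product: 32 (1S,4R,5S,6S,10S)-4,10-dihydroxydauc-8-en-6-yl 4-(triisopropylsilyloxy)benzoate
Conditions: NaBH4, CeCl3·7H2O, MeOH, −78 °C
Reagents that add atoms: none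
Why: Luche 1,2-reduction of the enone. Hydride attacks C10 from the α face, opposite the angular methyl on the neighbouring quaternary C1, so the hydroxyl ends on the β face (10S). The aryl ester and the hindered aryl silyl ether survive the short, cold reaction.

Step 23
Reactants: 32 (1S,4R,5S,6S,10S)-4,10-dihydroxydauc-8-en-6-yl 4-(triisopropylsilyloxy)benzoate; 33 angelic acid
Product: 35 (1S,4R,5S,6S,10S)-4-hydroxy-10-[(Z)-2-methylbut-2-enoyloxy]dauc-8-en-6-yl 4-(triisopropylsilyloxy)benzoate, via (Z)-2-methylbut-2-enoic 2,4,6-trichlorobenzoic anhydride 34 (not isolated)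
Conditions: 33, 2,4,6-trichlorobenzoyl chloride, Et3N, toluene, rt; then 32, 80 °C
Reagents that add atoms: none
Why: Yamaguchi-type mixed-anhydride esterification run without DMAP, the usual way to make angelates without isomerisation to the tiglate. The alcohol attacks the less hindered angeloyl carbonyl, and the tertiary C4 alcohol does not react.

Step 24
Reactants: 35 (1S,4R,5S,6S,10S)-4-hydroxy-10-[(Z)-2-methylbut-2-enoyloxy]dauc-8-en-6-yl 4-(triisopropylsilyloxy)benzoate
Product: 36 (1S,4R,5S,6S,10S)-4-hydroxy-6-(4-hydroxybenzoyloxy)dauc-8-en-10-yl (Z)-2-methylbut-2-enoate (CNP0273650.10)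
Conditions: Bu4NF, AcOH (1:1), THF, 0 °C
Reagents that add atoms: none
Why: Buffered fluoride cleavage of the electron-poor aryl silyl ether, which is fast at 0 °C; the acetic acid keeps the phenoxide from attacking the angelate or the aryl ester.

## Compound list

1 | methyl (R)-3-hydroxy-2-methylpropanoate | COC(=O)[C@H](C)CO | starting material
2 | methyl (R)-3-(tert-butyldimethylsilyloxy)-2-methylpropanoate | COC(=O)[C@H](C)CO[Si](C)(C)C(C)(C)C | intermediate
3 | (S)-3-(tert-butyldimethylsilyloxy)-2-methylpropan-1-ol | OC[C@H](C)CO[Si](C)(C)C(C)(C)C | intermediate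
4 | (R)-tert-butyl(3-iodo-2-methylpropoxy)dimethylsilane | IC[C@H](C)CO[Si](C)(C)C(C)(C)C | intermediate
5 | methyl acetoacetate | COC(=O)CC(C)=O | starting material
6 | lithium sodium dianion of methyl acetoacetate | [Li+].[Na+].[CH2-]C(=O)[CH-]C(=O)OC | intermediate
7 | methyl (S)-7-(tert-butyldimethylsilyloxy)-6-methyl-3-oxoheptanoate | COC(=O)CC(=O)CC[C@H](C)CO[Si](C)(C)C(C)(C)C | intermediate
8 | methyl (S)-7-(tert-butyldimethylsilyloxy)-2-diazo-6-methyl-3-oxoheptanoate | COC(=O)C(=[N+]=[N-])C(=O)CC[C@H](C)CO[Si](C)(C)C(C)(C)C | intermediate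
9 | methyl (S)-2-diazo-7-hydroxy-6-methyl-3-oxoheptanoate | COC(=O)C(=[N+]=[N-])C(=O)CC[C@H](C)CO | intermediate
10 | methyl (6S)-2-diazo-6-methyl-3-oxo-7-(pivaloyloxy)heptanoate | COC(=O)C(=[N+]=[N-])C(=O)CC[C@H](C)COC(=O)C(C)(C)C | intermediate
11 | methyl (1R,5S)-5-methyl-2-oxo-5-(pivaloyloxymethyl)cyclopentane-1-carboxylate | COC(=O)[C@@H]1[C@@](C)(COC(=O)C(C)(C)C)CCC1=O | intermediate
12 | methyl (1R,2R,5S)-2-hydroxy-5-methyl-5-(pivaloyloxymethyl)cyclopentane-1-carboxylate | COC(=O)[C@@H]1[C@@](C)(COC(=O)C(C)(C)C)CC[C@H]1O | intermediate
13 | (1R,2S,3S)-2,3-bis(hydroxymethyl)-3-methylcyclopentan-1-ol | OC[C@@H]1[C@@](C)(CO)CC[C@H]1O | intermediate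
14 | (1R,2S,3S)-2,3-bis[(tert-butyldimethylsilyloxy)methyl]-3-methylcyclopentan-1-ol | CC(C)(C)[Si](C)(C)OC[C@@H]1[C@@](C)(CO[Si](C)(C)C(C)(C)C)CC[C@H]1O | intermediate
15 | (2S,3S)-2,3-bis[(tert-butyldimethylsilyloxy)methyl]-3-methylcyclopentan-1-one | CC(C)(C)[Si](C)(C)OC[C@@H]1[C@@](C)(CO[Si](C)(C)C(C)(C)C)CCC1=O | intermediate
16 | isopropylmagnesium chloride | CC(C)[Mg]Cl | starting material
17 | isopropylcerium dichloride | CC(C)[Ce](Cl)Cl | intermediate
18 | (1R,2S,3S)-2,3-bis[(tert-butyldimethylsilyloxy)methyl]-3-methyl-1-(propan-2-yl)cyclopentan-1-ol | CC(C)(C)[Si](C)(C)OC[C@@H]1[C@@](C)(CO[Si](C)(C)C(C)(C)C)CC[C@@]1(O)C(C)C | intermediate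
19 | (1R,2S,3S)-2,3-bis(hydroxymethyl)-3-methyl-1-(propan-2-yl)cyclopentan-1-ol | OC[C@@H]1[C@@](C)(CO)CC[C@@]1(O)C(C)C | intermediate
20 | (1S,2R,3R)-3-hydroxy-1-methyl-3-(propan-2-yl)cyclopentane-1,2-dicarbaldehyde | O=C[C@@H]1[C@@](C)(C=O)CC[C@@]1(O)C(C)C | intermediate
21 | 3-bromo-2-methylprop-1-ene | C=C(C)CBr | starting material
22 | 2-methylallylindium sesquibromide | C=C(C)C[In](Br)CC(C)=C.C=C(C)C[In](Br)Br | intermediate
23 | (1S,2S,3R)-3-hydroxy-2-[(1S)-1-hydroxy-3-methylbut-3-en-1-yl]-1-methyl-3-(propan-2-yl)cyclopentane-1-carbaldehyde | C=C(C)C[C@H](O)[C@@H]1[C@@](C)(C=O)CC[C@@]1(O)C(C)C | intermediate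
24 | vinylmagnesium bromide | C=C[Mg]Br | starting material
25 | (1R,2S,3S)-2-[(1S)-1-hydroxy-3-methylbut-3-en-1-yl]-3-[(1RS)-1-hydroxyprop-2-en-1-yl]-3-methyl-1-(propan-2-yl)cyclopentan-1-ol | C=C(C)C[C@H](O)[C@@H]1[C@@](C)(C(O)C=C)CC[C@@]1(O)C(C)C | intermediate
26 | (1S,4R,5S,6S,10RS)-dauc-8-ene-4,6,10-triol | OC1C=C(C)C[C@H](O)[C@@H]2[C@]1(C)CC[C@@]2(O)C(C)C | intermediate
27 | (1S,4R,5S,6S)-4,6-dihydroxydauc-8-en-10-one | O=C1C=C(C)C[C@H](O)[C@@H]2[C@]1(C)CC[C@@]2(O)C(C)C | intermediate
28 | 4-hydroxybenzoic acid | OC(=O)c1ccc(O)cc1 | starting material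
29 | triisopropylsilyl 4-(triisopropylsilyloxy)benzoate | CC(C)[Si](C(C)C)(C(C)C)OC(=O)c1ccc(O[Si](C(C)C)(C(C)C)C(C)C)cc1 | intermediate
30 | 4-(triisopropylsilyloxy)benzoic acid | OC(=O)c1ccc(O[Si](C(C)C)(C(C)C)C(C)C)cc1 | intermediate
31 | (1S,4R,5S,6S)-4-hydroxy-10-oxodauc-8-en-6-yl 4-(triisopropylsilyloxy)benzoate | O=C1C=C(C)C[C@H](OC(=O)c2ccc(O[Si](C(C)C)(C(C)C)C(C)C)cc2)[C@@H]2[C@]1(C)CC[C@@]2(O)C(C)C | intermediate
32 | (1S,4R,5S,6S,10S)-4,10-dihydroxydauc-8-en-6-yl 4-(triisopropylsilyloxy)benzoate | O[C@H]1C=C(C)C[C@H](OC(=O)c2ccc(O[Si](C(C)C)(C(C)C)C(C)C)cc2)[C@@H]2[C@]1(C)CC[C@@]2(O)C(C)C | intermediate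
33 | angelic acid, (Z)-2-methylbut-2-enoic acid | C/C=C(/C)C(=O)O | starting material
34 | (Z)-2-methylbut-2-enoic 2,4,6-trichlorobenzoic anhydride | C/C=C(/C)C(=O)OC(=O)c1c(Cl)cc(Cl)cc1Cl | intermediate
35 | (1S,4R,5S,6S,10S)-4-hydroxy-10-[(Z)-2-methylbut-2-enoyloxy]dauc-8-en-6-yl 4-(triisopropylsilyloxy)benzoate | C/C=C(/C)C(=O)O[C@H]1C=C(C)C[C@H](OC(=O)c2ccc(O[Si](C(C)C)(C(C)C)C(C)C)cc2)[C@@H]2[C@]1(C)CC[C@@]2(O)C(C)C | intermediate
36 | (1S,4R,5S,6S,10S)-4-hydroxy-6-(4-hydroxybenzoyloxy)dauc-8-en-10-yl (Z)-2-methylbut-2-enoate | C/C=C(/C)C(=O)O[C@H]1C=C(C)C[C@H](OC(=O)c2ccc(O)cc2)[C@@H]2[C@]1(C)CC[C@@]2(O)C(C)C | target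

## Step count and least certain steps

Total: 24 steps. Longest linear sequence: 23 steps (steps 1–19 and 21–24); step 20 is a one-step side branch.

**Step 8 (key step).** The most likely failure is slow insertion. The methine is β to the acyloxy group and next to a branched carbon, so its C–H bond is inductively deactivated and the carbenoid may be lost to dimerisation or to reaction with traces of water. The fallback runs the cyclisation on a substrate whose oxygen substituent is not electron-withdrawing, so that site selectivity rests on ring size and C–H class alone; the five-membered mode should still prevail over insertion next to the silyl ether oxygen, but less securely. It sets out from 8. Rh2(OAc)4 in CH2Cl2 should convert 8 into methyl (1R,5S)-5-[(tert-butyldimethylsilyloxy)methyl]-5-methyl-2-oxocyclopentane-1-carboxylate F1. Hydrogenation of F1 as in step 9 should give methyl (1R,2R,5S)-5-[(tert-butyldimethylsilyloxy)methyl]-2-hydroxy-5-methylcyclopentane-1-carboxylate F2. LiAlH4 reduces only the ester of F2 and gives (1R,2S,3S)-3-[(tert-butyldimethylsilyloxy)methyl]-2-(hydroxymethyl)-3-methylcyclopentan-1-ol F3. Silylation of the primary hydroxyl of F3 with one equivalent of TBSCl returns to the route at 14.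

**Step 9.** The most likely failure is incomplete control of C5: the hindered keto ester may be reduced slowly, or the catalyst may not override the substrate, so that both C5 epimers are carried on. The fallback replaces catalyst control by separation. It sets out from 11. Acetalisation with ethane-1,2-diol, TsOH and benzene at reflux gives methyl (6R,7S)-7-methyl-7-(pivaloyloxymethyl)-1,4-dioxaspiro[4.4]nonane-6-carboxylate F4 together with its C6 epimer. LiAlH4 converts F4 into [(6S,7S)-7-methyl-1,4-dioxaspiro[4.4]nonane-6,7-diyl]dimethanol F5, and the epimers are separated by chromatography at this stage. Bis-silylation of F5 gives (6S,7S)-6,7-bis[(tert-butyldimethylsilyloxy)methyl]-7-methyl-1,4-dioxaspiro[4.4]nonane F6. Hydrolysis of the acetal of F6 with pyridinium tosylate in wet acetone returns to the route at 15.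

**Step 13.** The most likely failure is enolisation of the ketone or β-hydride reduction by the branched reagent, so that little tertiary alcohol forms. The fallback installs the isopropyl group in two steps with a nucleophile that can do neither. It sets out from 15. Isopropenylmagnesium bromide with CeCl3 in THF at −78 °C, adding anti to the C5 substituent, gives (1S,2S,3S)-2,3-bis[(tert-butyldimethylsilyloxy)methyl]-3-methyl-1-(prop-1-en-2-yl)cyclopentan-1-ol F7. Hydrogenation of the 1,1-disubstituted alkene of F7 with H2 over Pd/C in EtOAc returns to the route at 18.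

**Step 16.** The most likely failure is poor site selectivity: both aldehydes are hindered, so addition at C10 or at both carbonyls may compete with the chelation-assisted addition at C6. The fallback differentiates the two arms by protecting groups before either is oxidised. It sets out from 19. 2,2-Dimethoxypropane and pyridinium tosylate should close the acetal between the C4 and C6 oxygens, the only 1,3-diol that can form a six-membered acetal, and give [(4aS,5S,7aR)-2,2,5-trimethyl-7a-(propan-2-yl)hexahydro-2H-cyclopenta[d][1,3]dioxin-5-yl]methanol F8, in which the C10 hydroxyl is free. Swern oxidation of F8 gives (4aS,5S,7aR)-2,2,5-trimethyl-7a-(propan-2-yl)hexahydro-2H-cyclopenta[d][1,3]dioxine-5-carbaldehyde F9. Vinylmagnesium bromide adds to F9 and gives (1RS)-1-[(4aS,5S,7aR)-2,2,5-trimethyl-7a-(propan-2-yl)hexahydro-2H-cyclopenta[d][1,3]dioxin-5-yl]prop-2-en-1-ol F10 as both C10 epimers. Pyridinium tosylate in methanol removes the acetal from F10 and gives (1R,2S,3S)-2-(hydroxymethyl)-3-[(1RS)-1-hydroxyprop-2-en-1-yl]-3-methyl-1-(propan-2-yl)cyclopentan-1-ol F11. TEMPO with PhI(OAc)2 oxidises only the primary alcohol of F11 and gives (1R,2R,5S)-2-hydroxy-5-[(1RS)-1-hydroxyprop-2-en-1-yl]-5-methyl-2-(propan-2-yl)cyclopentane-1-carbaldehyde F12. The indium reaction of step 16, applied to F12 with its single aldehyde, returns to the route at 25.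

**Step 23.** The most likely failure is low conversion at the crowded C10 hydroxyl beside the quaternary C1, and under forcing conditions isomerisation of the angeloyl group to the tiglate. The fallback builds the Z-enoate on the alcohol instead of transferring it. It sets out from 32. Steglich esterification with 2-[bis(2,2,2-trifluoroethoxy)phosphoryl]propanoic acid gives (1S,4R,5S,6S,10S)-10-{2-[bis(2,2,2-trifluoroethoxy)phosphoryl]propanoyloxy}-4-hydroxydauc-8-en-6-yl 4-(triisopropylsilyloxy)benzoate F13. Still–Gennari olefination of F13 with acetaldehyde, KN(SiMe3)2 and 18-crown-6 in THF at −78 °C gives the Z-2-methylbut-2-enoate and returns to the route at 35.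

## Further compounds

F1 | step 8 | methyl (1R,5S)-5-[(tert-butyldimethylsilyloxy)methyl]-5-methyl-2-oxocyclopentane-1-carboxylate | COC(=O)[C@@H]1[C@@](C)(CO[Si](C)(C)C(C)(C)C)CCC1=O
F2 | step 8 | methyl (1R,2R,5S)-5-[(tert-butyldimethylsilyloxy)methyl]-2-hydroxy-5-methylcyclopentane-1-carboxylate | COC(=O)[C@@H]1[C@@](C)(CO[Si](C)(C)C(C)(C)C)CC[C@H]1O
F3 | step 8 | (1R,2S,3S)-3-[(tert-butyldimethylsilyloxy)methyl]-2-(hydroxymethyl)-3-methylcyclopentan-1-ol | OC[C@@H]1[C@@](C)(CO[Si](C)(C)C(C)(C)C)CC[C@H]1O
F4 | step 9 | methyl (6R,7S)-7-methyl-7-(pivaloyloxymethyl)-1,4-dioxaspiro[4.4]nonane-6-carboxylate | COC(=O)[C@@H]1[C@@](C)(COC(=O)C(C)(C)C)CCC12OCCO2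
F5 | step 9 | [(6S,7S)-7-methyl-1,4-dioxaspiro[4.4]nonane-6,7-diyl]dimethanol | OC[C@@H]1[C@@](C)(CO)CCC12OCCO2
F6 | step 9 | (6S,7S)-6,7-bis[(tert-butyldimethylsilyloxy)methyl]-7-methyl-1,4-dioxaspiro[4.4]nonane | CC(C)(C)[Si](C)(C)OC[C@@H]1[C@@](C)(CO[Si](C)(C)C(C)(C)C)CCC12OCCO2
F7 | step 13 | (1S,2S,3S)-2,3-bis[(tert-butyldimethylsilyloxy)methyl]-3-methyl-1-(prop-1-en-2-yl)cyclopentan-1-ol | CC(C)(C)[Si](C)(C)OC[C@@H]1[C@@](C)(CO[Si](C)(C)C(C)(C)C)CC[C@@]1(O)C(C)=C
F8 | step 16 | [(4aS,5S,7aR)-2,2,5-trimethyl-7a-(propan-2-yl)hexahydro-2H-cyclopenta[d][1,3]dioxin-5-yl]methanol | CC2(C)OC[C@@H]1[C@@](C)(CO)CC[C@@]1(O2)C(C)C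
F9 | step 16 | (4aS,5S,7aR)-2,2,5-trimethyl-7a-(propan-2-yl)hexahydro-2H-cyclopenta[d][1,3]dioxine-5-carbaldehyde | CC2(C)OC[C@@H]1[C@@](C)(C=O)CC[C@@]1(O2)C(C)C
F10 | step 16 | (1RS)-1-[(4aS,5S,7aR)-2,2,5-trimethyl-7a-(propan-2-yl)hexahydro-2H-cyclopenta[d][1,3]dioxin-5-yl]prop-2-en-1-ol | CC2(C)OC[C@@H]1[C@@](C)(C(O)C=C)CC[C@@]1(O2)C(C)C
F11 | step 16 | (1R,2S,3S)-2-(hydroxymethyl)-3-[(1RS)-1-hydroxyprop-2-en-1-yl]-3-methyl-1-(propan-2-yl)cyclopentan-1-ol | OC[C@@H]1[C@@](C)(C(O)C=C)CC[C@@]1(O)C(C)C
F12 | step 16 | (1R,2R,5S)-2-hydroxy-5-[(1RS)-1-hydroxyprop-2-en-1-yl]-5-methyl-2-(propan-2-yl)cyclopentane-1-carbaldehyde | O=C[C@@H]1[C@@](C)(C(O)C=C)CC[C@@]1(O)C(C)C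
F13 | step 23 | (1S,4R,5S,6S,10S)-10-{2-[bis(2,2,2-trifluoroethoxy)phosphoryl]propanoyloxy}-4-hydroxydauc-8-en-6-yl 4-(triisopropylsilyloxy)benzoate | CC(C(=O)O[C@H]1C=C(C)C[C@H](OC(=O)c2ccc(O[Si](C(C)C)(C(C)C)C(C)C)cc2)[C@@H]2[C@]1(C)CC[C@@]2(O)C(C)C)P(=O)(OCC(F)(F)F)OCC(F)(F)F
A1 | alternative 1 | (1S,4R,5S,6S,10S)-8-methylidene-4-(triethylsilyloxy)daucane-6,10-diol | O[C@H]1CC(=C)C[C@H](O)[C@@H]2[C@]1(C)CC[C@@]2(O[Si](CC)(CC)CC)C(C)C
A2 | alternative 1 | (1S,2R,3R)-1-methyl-3-(propan-2-yl)-3-(triethylsilyloxy)cyclopentane-1,2-dicarbaldehyde | O=C[C@@H]1[C@@](C)(C=O)CC[C@@]1(O[Si](CC)(CC)CC)C(C)C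
A3 | alternative 1 | 3-iodo-2-(iodomethyl)prop-1-ene | C=C(CI)CI
A4 | alternative 2 | (2S,3R)-2-(hydroxymethyl)-3-methyl-3-vinylcyclopentan-1-one | OC[C@@H]1[C@@](C)(C=C)CCC1=O
A5 | alternative 2 | 3-methylcyclopent-2-en-1-one | CC1=CC(=O)CC1
A6 | alternative 2 | formaldehyde | C=O
A7 | alternative 3 | (1R,4R,8S)-dauca-5,9-dien-4-ol triethylsilyl ether | C1=C[C@@H](C)CC=C2[C@]1(C)CC[C@@]2(O[Si](CC)(CC)CC)C(C)C
A8 | alternative 3 | (3R,6E)-6-methyl-7-(2-methylcyclopropyl)-3-(propan-2-yl)-3-(triethylsilyloxy)hept-6-en-1-yne | C#C[C@](CC/C(C)=C/C1CC1C)(O[Si](CC)(CC)CC)C(C)C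
A9 | alternative 3 | (S)-terpinen-4-ol | CC1=CC[C@@](O)(CC1)C(C)C
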